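**Retrosynthetic overview** (chain numbered C1 = CO2H to C24 = lactone C=O; C9' = hydroxymethyl carbon)
1. Late disconnections: C11–C12 (alkenyl–alkenyl Suzuki), C17–C18 (Stille), C8–C9 (allenylzinc addition to a C8 aldehyde), C3–C4 (B-alkyl Suzuki with an acetoacetate enol triflate).
2. The strategy rests on the C5(CH3)–C6(OH)–C7(CH3) triad: three contiguous CH stereocentres of the same local sense, made by three successive one-carbon insertions into a C–B bond under one (R,R)-1,2-dicyclohexylethanediol director; C4 follows by a fourth, achiral insertion.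
3. C9 comes from an enantioenriched propargylic mesylate, C15 from (R)-3-bromo-2-methylpropan-1-ol, C20/C21 from an anti-crotylboration.
4. The only ring, the dihydropyranone O–C20–C21–C22=C23–C24, is closed by ring-closing metathesis of an acrylate before the fragment couplings.

Key step: step 5

Assumption: the SMILES is taken literally, i.e. (5R,6R,7R,9S,15S) with a trans-(2R,3S) lactone (C20 R, C21 S) and 2E,10E,12E,16Z,18E geometry. The C8 carbinol configuration in 27–45 is of no consequence because C8 is oxidised in step 34.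

**Route**

Step 1
Reactants: 1 2-(bromomethyl)-4,4,5,5-tetramethyl-1,3,2-dioxaborolane; 2 benzyl alcohol
Product: 3 2-[(benzyloxy)methyl]-4,4,5,5-tetramethyl-1,3,2-dioxaborolane
Conditions: NaH, THF, 0 °C; then 1, 0 °C to rt
Reagents that add atoms: none
Why: The alkoxide adds to boron and benzyloxy migrates to carbon with loss of bromide (borate 1,2-shift, the standard substitution of an α-halo boronic ester).

Step 2
Reactants: 3 2-[(benzyloxy)methyl]-4,4,5,5-tetramethyl-1,3,2-dioxaborolane; 4 (1R,2R)-1,2-dicyclohexylethane-1,2-diol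
Product: 6 (4R,5R)-2-[(benzyloxy)methyl]-4,5-dicyclohexyl-1,3,2-dioxaborolane, via [(benzyloxy)methyl]boronic acid 5 (not isolated)
Conditions: NaIO4, NH4OAc, acetone/H2O, rt; extraction; then 4, MgSO4, Et2O, rt
Reagents that add atoms: none
Why: Periodate cleaves the released pinacol irreversibly, which pulls the hydrolysis to the boronic acid, and this condenses with the C2-symmetric diol to the robust dioxaborolane (oxidative pinacol removal, then esterification).

Step 3
Reactants: 6 (4R,5R)-2-[(benzyloxy)methyl]-4,5-dicyclohexyl-1,3,2-dioxaborolane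
Product: 8 (4R,5R)-2-[(2S)-1-(benzyloxy)propan-2-yl]-4,5-dicyclohexyl-1,3,2-dioxaborolane, via (S)-α-chloro boronate 7 (not isolated)
Conditions: CH2Cl2, n-BuLi, THF, −100 °C; 6; ZnCl2, −100 °C to rt; then MeMgBr, THF, −78 °C to rt
Reagents that add atoms: dichloromethane ClCCl; methylmagnesium bromide C[Mg]Br
Why: Matteson homologation: LiCHCl2 forms a borate, ZnCl2-promoted 1,2-migration expels the chloride selected by the (R,R) director to give the (S)-α-chloro boronate 7, and MeMgBr displaces the remaining chloride with inversion through a second borate, which sets C7.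

Step 4
Reactants: 8 (4R,5R)-2-[(2S)-1-(benzyloxy)propan-2-yl]-4,5-dicyclohexyl-1,3,2-dioxaborolane; 2 benzyl alcohol
Product: 10 (4R,5R)-2-[(1R,2S)-1,3-bis(benzyloxy)-2-methylpropyl]-4,5-dicyclohexyl-1,3,2-dioxaborolane, via (1S,2S)-α-chloro boronate 9 (not isolated)
Conditions: CH2Cl2, n-BuLi, THF, −100 °C; 8; ZnCl2, −100 °C to rt; then LiOBn (from 2 and n-BuLi), THF/DMSO, −78 °C to rt
Reagents that add atoms: dichloromethane ClCCl
Why: Second Matteson cycle: the same director-controlled insertion gives (S)-chloride 9, and lithium benzyloxide adds to boron and migrates with inversion, which sets the C6 carbinol as its benzyl ether.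

Step 5
Reactants: 10 (4R,5R)-2-[(1R,2S)-1,3-bis(benzyloxy)-2-methylpropyl]-4,5-dicyclohexyl-1,3,2-dioxaborolane
Product: 12 (4R,5R)-2-[(2S,3R,4S)-3,5-bis(benzyloxy)-4-methylpentan-2-yl]-4,5-dicyclohexyl-1,3,2-dioxaborolane, via (1S)-α-chloro boronate 11 (not isolated)
Conditions: CH2Cl2, n-BuLi, THF, −100 °C; 10; ZnCl2, −100 °C to rt; then MeMgBr, THF, −78 °C to rt
Reagents that add atoms: dichloromethane ClCCl; methylmagnesium bromide C[Mg]Br
Why: LiCHCl2 adds to boron of 10 to give a borate, and with ZnCl2 the C6 carbon migrates from boron to the CHCl2 carbon with loss of one chloride (C5–C6 bond); MeMgBr then adds to boron and methyl migrates to C5 with loss of the second chloride (C5–CH3 bond). This is the Matteson homologation of a chiral diol boronic ester followed by Grignard displacement, here in its third turn, and no ring is closed. C5 is controlled by the (R,R)-dicyclohexylethanediol director: in the zinc-bound borate only one of the two diastereotopic chlorides is displaced readily, which should give the (S)-α-chloro boronate 11, and the methyl transfer is stereospecific with inversion at C5. The migrating C6 keeps its configuration, so C7, C6 and C5 end with the same local sense, as the target requires. The selectivity needed is between the two chlorides and against epimerisation of 11 by free chloride; the C2-symmetric director, the ZnCl2 (which speeds the migration and binds chloride) and immediate use of 11 secure it. β-Elimination of the C6 benzyloxy group from the borates is the side reaction to suppress by low temperature.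

Step 6
Reactants: 12 (4R,5R)-2-[(2S,3R,4S)-3,5-bis(benzyloxy)-4-methylpentan-2-yl]-4,5-dicyclohexyl-1,3,2-dioxaborolane
Product: 13 (4R,5R)-2-[(2R,3R,4S)-3,5-bis(benzyloxy)-2,4-dimethylpentyl]-4,5-dicyclohexyl-1,3,2-dioxaborolane
Conditions: ICH2Cl, n-BuLi, THF, −78 °C to rt
Reagents that add atoms: chloroiodomethane ClCI
Why: LiCH2Cl generated in the presence of the boronate inserts CH2 by borate formation and 1,2-migration of C5 with retention (Matteson methylene homologation), which forms C4–C5 and leaves a primary C4–B bond.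

Step 7
Reactants: 13 (4R,5R)-2-[(2R,3R,4S)-3,5-bis(benzyloxy)-2,4-dimethylpentyl]-4,5-dicyclohexyl-1,3,2-dioxaborolane
Product: 14 (2S,3R,4R)-5-[(4R,5R)-4,5-dicyclohexyl-1,3,2-dioxaborolan-2-yl]-2,4-dimethylpentane-1,3-diol
Conditions: H2 (1 atm), Pd/C (10% palladium on carbon), EtOAc, rt
Reagents that add atoms: none
Why: Hydrogenolysis of both benzyl ethers is done while the molecule has no alkene, and the hindered alkyl dioxaborolane is inert to neutral hydrogenation.

Step 8
Reactants: 14 (2S,3R,4R)-5-[(4R,5R)-4,5-dicyclohexyl-1,3,2-dioxaborolan-2-yl]-2,4-dimethylpentane-1,3-diol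
Product: 15 (4R,5R)-2-{(2R,3R,4S)-3,5-bis[(tert-butyldimethylsilyl)oxy]-2,4-dimethylpentyl}-4,5-dicyclohexyl-1,3,2-dioxaborolane
Conditions: TBSOTf, 2,6-lutidine, CH2Cl2, −78 to 0 °C
Reagents that add atoms: tert-butyldimethylsilyl triflate CC(C)(C)[Si](C)(C)OS(=O)(=O)C(F)(F)F
Why: The silyl triflate with lutidine silylates both the primary and the hindered secondary hydroxyl (standard silyl ether formation).

Step 9
Reactants: 15 (4R,5R)-2-{(2R,3R,4S)-3,5-bis[(tert-butyldimethylsilyl)oxy]-2,4-dimethylpentyl}-4,5-dicyclohexyl-1,3,2-dioxaborolane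
Product: 16 potassium {(2R,3R,4S)-3,5-bis[(tert-butyldimethylsilyl)oxy]-2,4-dimethylpentyl}trifluoroborate
Conditions: KHF2, MeOH/H2O, rt; diol 4 removed by trituration with Et2O/hexane
Reagents that add atoms: potassium hydrogen difluoride F.[F-].[K+]
Why: KHF2 exchanges the diol for fluoride to give the trifluoroborate salt, driven by B–F bond strength and by separation of the salt from the released director, and alkyl TBS ethers should tolerate KHF2 at room temperature.

Step 10
Reactants: 17 ethyl acetoacetate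
Product: 18 ethyl (E)-3-[(trifluoromethylsulfonyl)oxy]but-2-enoate
Conditions: Tf2O, aq. Me4NOH, toluene, 5 °C
Reagents that add atoms: triflic anhydride O=S(=O)(OS(=O)(=O)C(F)(F)F)C(F)(F)F
Why: Under Schotten–Baumann conditions with the non-coordinating Me4N+ counter-ion the open, non-chelated enolate is O-sulfonylated, which should give the (E)-enol triflate (OTf trans to CO2Et).

Step 11
Reactants: 16 potassium {(2R,3R,4S)-3,5-bis[(tert-butyldimethylsilyl)oxy]-2,4-dimethylpentyl}trifluoroborate; 18 ethyl (E)-3-[(trifluoromethylsulfonyl)oxy]but-2-enoate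
Product: 19 ethyl (2E,5R,6R,7S)-6,8-bis[(tert-butyldimethylsilyl)oxy]-3,5,7-trimethyloct-2-enoate
Conditions: PdCl2(dppf)·CH2Cl2 (10 mol%), Cs2CO3, THF/H2O 10:1, 65 °C
Reagents that add atoms: none
Why: B-alkyl Suzuki–Miyaura coupling of a primary alkyltrifluoroborate with an alkenyl triflate (dppf suppresses β-hydride elimination) proceeds with retention at the triflate carbon, which forms C3–C4 and fixes 2E.

Step 12
Reactants: 19 ethyl (2E,5R,6R,7S)-6,8-bis[(tert-butyldimethylsilyl)oxy]-3,5,7-trimethyloct-2-enoate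
Product: 20 ethyl (2E,5R,6R,7S)-6-[(tert-butyldimethylsilyl)oxy]-8-hydroxy-3,5,7-trimethyloct-2-enoate
Conditions: HF·pyridine, pyridine, THF, 0 °C to rt
Reagents that add atoms: none
Why: Buffered HF·pyridine cleaves the unhindered primary TBS ether much faster than the secondary one, which is flanked by two methyl-bearing carbons (selective desilylation).

Step 13
Reactants: 20 ethyl (2E,5R,6R,7S)-6-[(tert-butyldimethylsilyl)oxy]-8-hydroxy-3,5,7-trimethyloct-2-enoate
Product: 21 ethyl (2E,5R,6R,7R)-6-[(tert-butyldimethylsilyl)oxy]-3,5,7-trimethyl-8-oxooct-2-enoate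
Conditions: Dess–Martin periodinane, NaHCO3, CH2Cl2, 0 °C to rt; used crude
Reagents that add atoms: none
Why: Dess–Martin oxidation under buffered, non-basic conditions should give the α-methyl aldehyde without epimerisation at C7.

Step 14
Reactants: 22 (tert-butyldimethylsilyloxy)acetaldehyde
Product: 23 rac-1-[(tert-butyldimethylsilyl)oxy]pent-3-yn-2-ol
Conditions: CH3C≡CMgBr, THF, −78 to 0 °C; aq. NH4Cl
Reagents that add atoms: 1-propynylmagnesium bromide CC#C[Mg]Br
Why: Grignard addition of the alkynyl nucleophile to the aldehyde gives the propargylic alcohol.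

Step 15
Reactants: 23 rac-1-[(tert-butyldimethylsilyl)oxy]pent-3-yn-2-ol
Product: 24 1-[(tert-butyldimethylsilyl)oxy]pent-3-yn-2-one
Conditions: Dess–Martin periodinane, NaHCO3, CH2Cl2, rt
Reagents that add atoms: none
Why: Dess–Martin oxidation of a secondary propargylic alcohol to the ynone.

Step 16
Reactants: 24 1-[(tert-butyldimethylsilyl)oxy]pent-3-yn-2-one
Product: 25 (R)-1-[(tert-butyldimethylsilyl)oxy]pent-3-yn-2-ol
Conditions: RuCl[(S,S)-TsDPEN](p-cymene) (1 mol%), i-PrOH, rt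
Reagents that add atoms: none
Why: Noyori asymmetric transfer hydrogenation of an ynone, in which the alkynyl group is the π-directing substituent; the (S,S) catalyst should give the same spatial sense as in (S)-alkynyl methyl carbinols, which is R here because CH2OSi outranks the alkynyl group (to be checked by Mosher analysis, the (R,R) catalyst giving the antipode).

Step 17
Reactants: 25 (R)-1-[(tert-butyldimethylsilyl)oxy]pent-3-yn-2-ol
Product: 26 (R)-1-[(tert-butyldimethylsilyl)oxy]pent-3-yn-2-yl methanesulfonate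
Conditions: MsCl, Et3N, CH2Cl2, −78 to 0 °C; used without chromatography
Reagents that add atoms: methanesulfonyl chloride CS(=O)(=O)Cl
Why: Mesylation of the secondary alcohol with retention activates the propargylic carbon.

Step 18
Reactants: 21 ethyl (2E,5R,6R,7R)-6-[(tert-butyldimethylsilyl)oxy]-3,5,7-trimethyl-8-oxooct-2-enoate; 26 (R)-1-[(tert-butyldimethylsilyl)oxy]pent-3-yn-2-yl methanesulfonate
Product: 27 ethyl (2E,5R,6R,7S,8R,9S)-6-[(tert-butyldimethylsilyl)oxy]-9-{[(tert-butyldimethylsilyl)oxy]methyl}-8-hydroxy-3,5,7-trimethyldodec-2-en-10-ynoate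
Conditions: Pd(OAc)2 (5 mol%), PPh3 (5 mol%), Et2Zn (3 equiv), THF, −78 to −20 °C
Reagents that add atoms: none
Why: Marshall propargylation: zerovalent palladium ionises the mesylate by anti SN2' attack, Et2Zn takes over the allenyl group with retention, and the allenylzinc adds to the aldehyde through a cyclic SE2' transition state, so C9 is set by the mesylate with net inversion at the propargylic carbon and C8–C9 should be anti (the C8 epimer converges in step 34).

Step 19
Reactants: 27 ethyl (2E,5R,6R,7S,8R,9S)-6-[(tert-butyldimethylsilyl)oxy]-9-{[(tert-butyldimethylsilyl)oxy]methyl}-8-hydroxy-3,5,7-trimethyldodec-2-en-10-ynoate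
Product: 29 ethyl (2E,5R,6R,7S,8R,9S,10E)-6-[(tert-butyldimethylsilyl)oxy]-9-{[(tert-butyldimethylsilyl)oxy]methyl}-8-hydroxy-11-iodo-3,5,7-trimethyldodeca-2,10-dienoate, via C11 vinylstannane 28 (not isolated)
Conditions: Bu3SnH (slow addition), PdCl2(PPh3)2 (5 mol%), THF, 0 °C to rt; then I2, CH2Cl2, 0 °C
Reagents that add atoms: tributyltin hydride CCCC[SnH](CCCC)CCCC (tin stays only in 28); iodine II
Why: Palladium-catalysed syn hydrostannation should place tin on the less hindered, methyl-bearing alkyne carbon C11, remote from the branched C9, and tin–iodine exchange then proceeds with retention to the (E)-2-iodo-2-alkene.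

Step 20
Reactants: 29 ethyl (2E,5R,6R,7S,8R,9S,10E)-6-[(tert-butyldimethylsilyl)oxy]-9-{[(tert-butyldimethylsilyl)oxy]methyl}-8-hydroxy-11-iodo-3,5,7-trimethyldodeca-2,10-dienoate
Product: 30 (2E,5R,6R,7S,8R,9S,10E)-6-[(tert-butyldimethylsilyl)oxy]-9-{[(tert-butyldimethylsilyl)oxy]methyl}-8-hydroxy-11-iodo-3,5,7-trimethyldodeca-2,10-dienoic acid
Conditions: KOSiMe3, THF, rt to 40 °C; aq. KHSO4 work-up
Reagents that add atoms: potassium trimethylsilanolate C[Si](C)(C)[O-].[K+]
Why: Anhydrous silanolate ester cleavage frees the acid at the last stage without base-sensitive groups, and the TBS ethers and the vinyl iodide should survive.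

Step 21
Reactants: 31 prop-2-yn-1-ol
Product: 32 (E)-3-(tributylstannyl)prop-2-en-1-ol
Conditions: Bu3SnH, AIBN (cat.), neat, 80 °C; chromatography
Reagents that add atoms: tributyltin hydride CCCC[SnH](CCCC)CCCC
Why: Radical hydrostannation of the terminal alkyne equilibrates through reversible stannyl radical addition to the thermodynamically preferred (E)-β-stannyl alkene.

Step 22
Reactants: 32 (E)-3-(tributylstannyl)prop-2-en-1-ol
Product: 33 (E)-3-(tributylstannyl)prop-2-enal
Conditions: MnO2, CH2Cl2, rt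
Reagents that add atoms: none
Why: MnO2 oxidises the allylic alcohol to the enal without touching the C–Sn bond.

Step 23
Reactants: 33 (E)-3-(tributylstannyl)prop-2-enal
Product: 34 (1E,3S,4S)-4-methyl-1-(tributylstannyl)hexa-1,5-dien-3-ol
Conditions: (E)-but-2-ene, n-BuLi, KOt-Bu, THF, −78 to −45 °C; (−)-Ipc2BOMe; BF3·OEt2, −78 °C; then 33, −78 °C; NaOH, H2O2
Reagents that add atoms: (E)-but-2-ene C/C=C/C
Why: Brown crotylboration: the (E)-crotylborane reacts through a chair transition state to give the anti adduct, and the isopinocampheyl groups derived from (+)-α-pinene select the aldehyde face, which sets C20 and C21 (assignment to be confirmed by Mosher analysis).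

Step 24
Reactants: 34 (1E,3S,4S)-4-methyl-1-(tributylstannyl)hexa-1,5-dien-3-ol
Product: 35 (1E,3S,4S)-4-methyl-1-(tributylstannyl)hexa-1,5-dien-3-yl prop-2-enoate
Conditions: acryloyl chloride, i-Pr2NEt, DMAP (cat.), CH2Cl2, −78 to 0 °C
Reagents that add atoms: acryloyl chloride C=CC(=O)Cl
Why: O-Acylation of the secondary allylic alcohol installs the acrylate needed for ring closure.

Step 25
Reactants: 35 (1E,3S,4S)-4-methyl-1-(tributylstannyl)hexa-1,5-dien-3-yl prop-2-enoate
Product: 36 (5S,6S)-5-methyl-6-[(E)-2-(tributylstannyl)ethenyl]-5,6-dihydro-2H-pyran-2-one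
Conditions: second-generation Grubbs catalyst (5 mol%), CH2Cl2 (0.005 M), 40 °C
Reagents that add atoms: none
Why: Ring-closing metathesis: the ruthenium carbene loads on the monosubstituted C22 vinyl group and closes onto the acrylate to the six-membered lactone (C22=C23), while the hindered stannyl-substituted internal alkene should stay out of the reaction.

Step 26
Reactants: 37 (R)-3-bromo-2-methylpropan-1-ol
Product: 38 (R)-(3-bromo-2-methylpropoxy)(tert-butyl)dimethylsilane
Conditions: TBSCl, imidazole, CH2Cl2, rt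
Reagents that add atoms: tert-butyldimethylsilyl chloride CC(C)(C)[Si](C)(C)Cl
Why: Silylation blocks the hydroxyl so that the following acetylide cannot form an oxetane through the alkoxide.

Step 27
Reactants: 38 (R)-(3-bromo-2-methylpropoxy)(tert-butyl)dimethylsilane
Product: 39 (S)-tert-butyldimethyl[(2-methylpent-4-yn-1-yl)oxy]silane
Conditions: LiC≡CH·H2NCH2CH2NH2, DMSO, 0 °C to rt
Reagents that add atoms: lithium acetylide–ethylenediamine complex [Li]C#C.NCCN
Why: SN2 alkynylation of the primary bromide in DMSO forms C13–C14 without touching the C15 stereocentre.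

Step 28
Reactants: 39 (S)-tert-butyldimethyl[(2-methylpent-4-yn-1-yl)oxy]silane
Product: 40 tert-butyldimethyl{[(2S,4E)-2-methyl-5-(4,4,5,5-tetramethyl-1,3,2-dioxaborolan-2-yl)pent-4-en-1-yl]oxy}silane
Conditions: pinacolborane, Cp2Zr(H)Cl (10 mol%), Et3N (10 mol%), neat, 60 °C
Reagents that add atoms: pinacolborane [H]B1OC(C)(C)C(C)(C)O1
Why: Zirconium-catalysed syn hydroboration of the terminal alkyne gives the (E)-alkenyl boronate with boron at the terminal carbon, which fixes 12E.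

Step 29
Reactants: 40 tert-butyldimethyl{[(2S,4E)-2-methyl-5-(4,4,5,5-tetramethyl-1,3,2-dioxaborolan-2-yl)pent-4-en-1-yl]oxy}silane
Product: 41 (2S,4E)-2-methyl-5-(4,4,5,5-tetramethyl-1,3,2-dioxaborolan-2-yl)pent-4-en-1-ol
Conditions: camphorsulfonic acid (10 mol%), MeOH/CH2Cl2, 0 °C
Reagents that add atoms: none
Why: Acid-catalysed methanolysis removes the primary TBS ether under fluoride-free conditions that the pinacol boronate tolerates.

Step 30
Reactants: 41 (2S,4E)-2-methyl-5-(4,4,5,5-tetramethyl-1,3,2-dioxaborolan-2-yl)pent-4-en-1-ol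
Product: 42 (2S,4E)-2-methyl-5-(4,4,5,5-tetramethyl-1,3,2-dioxaborolan-2-yl)pent-4-enal
Conditions: Dess–Martin periodinane, NaHCO3, CH2Cl2, 0 °C; used crude
Reagents that add atoms: none
Why: Buffered Dess–Martin oxidation should give the α-methyl aldehyde without epimerisation at C15.

Step 31
Reactants: 42 (2S,4E)-2-methyl-5-(4,4,5,5-tetramethyl-1,3,2-dioxaborolan-2-yl)pent-4-enal
Product: 43 2-[(1E,4S,5Z)-6-iodo-4-methylhepta-1,5-dien-1-yl]-4,4,5,5-tetramethyl-1,3,2-dioxaborolane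
Conditions: EtPPh3I, n-BuLi, THF, rt; I2, −78 °C; NaN(SiMe3)2, −20 °C; then 42, −78 °C
Reagents that add atoms: ethyltriphenylphosphonium iodide CC[P+](c1ccccc1)(c1ccccc1)c1ccccc1.[I-]; iodine II
Why: Stork–Zhao-type Wittig olefination with the α-iodo ylide should give the (Z)-2-iodo-2-alkene (iodine cis to C15) under kinetic control at low temperature, which also protects the α-stereocentre.

Step 32
Reactants: 43 2-[(1E,4S,5Z)-6-iodo-4-methylhepta-1,5-dien-1-yl]-4,4,5,5-tetramethyl-1,3,2-dioxaborolane; 36 (5S,6S)-5-methyl-6-[(E)-2-(tributylstannyl)ethenyl]-5,6-dihydro-2H-pyran-2-one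
Product: 44 (5S,6R)-5-methyl-6-[(1E,3Z,5S,7E)-3,5-dimethyl-8-(4,4,5,5-tetramethyl-1,3,2-dioxaborolan-2-yl)octa-1,3,7-trien-1-yl]-5,6-dihydro-2H-pyran-2-one
Conditions: Pd2(dba)3 (5 mol%), AsPh3, NMP, rt to 40 °C, dark
Reagents that add atoms: none
Why: Stille coupling forms C17–C18 with retention at both alkenes under neutral conditions that spare the lactone, and the pinacol boronate stays inert because no base is present.

Step 33
Reactants: 30 (2E,5R,6R,7S,8R,9S,10E)-6-[(tert-butyldimethylsilyl)oxy]-9-{[(tert-butyldimethylsilyl)oxy]methyl}-8-hydroxy-11-iodo-3,5,7-trimethyldodeca-2,10-dienoic acid; 44 (5S,6R)-5-methyl-6-[(1E,3Z,5S,7E)-3,5-dimethyl-8-(4,4,5,5-tetramethyl-1,3,2-dioxaborolan-2-yl)octa-1,3,7-trien-1-yl]-5,6-dihydro-2H-pyran-2-one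
Product: 45 (2E,5R,6R,7S,8R,9S,10E,12E,15S,16Z,18E)-6-[(tert-butyldimethylsilyl)oxy]-9-{[(tert-butyldimethylsilyl)oxy]methyl}-8-hydroxy-3,5,7,11,15,17-hexamethyl-19-[(2R,3S)-3-methyl-6-oxo-3,6-dihydro-2H-pyran-2-yl]nonadeca-2,10,12,16,18-pentaenoic acid
Conditions: Pd(PPh3)4 (10 mol%), TlOEt (3 equiv), degassed THF/H2O 3:1, rt, short reaction time; pH 4 buffer
Reagents that add atoms: none
Why: Alkenyl–alkenyl Suzuki–Miyaura coupling forms C11–C12 with retention on both partners, and TlOEt makes transmetalation fast at room temperature so that the lactone meets base only briefly and C8 is still a carbinol with no epimerisable α-centre.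

Step 34
Reactants: 45 (2E,5R,6R,7S,8R,9S,10E,12E,15S,16Z,18E)-6-[(tert-butyldimethylsilyl)oxy]-9-{[(tert-butyldimethylsilyl)oxy]methyl}-8-hydroxy-3,5,7,11,15,17-hexamethyl-19-[(2R,3S)-3-methyl-6-oxo-3,6-dihydro-2H-pyran-2-yl]nonadeca-2,10,12,16,18-pentaenoic acid
Product: 46 (2E,5R,6R,7R,9S,10E,12E,15S,16Z,18E)-6-[(tert-butyldimethylsilyl)oxy]-9-{[(tert-butyldimethylsilyl)oxy]methyl}-3,5,7,11,15,17-hexamethyl-19-[(2R,3S)-3-methyl-6-oxo-3,6-dihydro-2H-pyran-2-yl]-8-oxononadeca-2,10,12,16,18-pentaenoic acid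
Conditions: Dess–Martin periodinane, NaHCO3, CH2Cl2, 0 °C to rt
Reagents that add atoms: none
Why: Dess–Martin oxidation of the only free hydroxyl gives the C8 ketone under neutral conditions that should not epimerise C7 or C9 or move the C10 alkene into conjugation.

Step 35
Reactants: 46 (2E,5R,6R,7R,9S,10E,12E,15S,16Z,18E)-6-[(tert-butyldimethylsilyl)oxy]-9-{[(tert-butyldimethylsilyl)oxy]methyl}-3,5,7,11,15,17-hexamethyl-19-[(2R,3S)-3-methyl-6-oxo-3,6-dihydro-2H-pyran-2-yl]-8-oxononadeca-2,10,12,16,18-pentaenoic acid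
Product: 47 (2E,5R,6R,7R,9S,10E,12E,15S,16Z,18E)-6-hydroxy-9-(hydroxymethyl)-3,5,7,11,15,17-hexamethyl-19-[(2R,3S)-3-methyl-6-oxo-3,6-dihydro-2H-pyran-2-yl]-8-oxononadeca-2,10,12,16,18-pentaenoic acid
Conditions: HF·pyridine, pyridine, THF, 0 °C to rt (plastic vessel)
Reagents that add atoms: none
Why: Pyridine-buffered HF removes both TBS ethers under mildly acidic, non-basic conditions, which avoids retro-aldol loss of the C9 hydroxymethyl group, β-elimination and lactone opening.

**Compound list**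
1 | 2-(bromomethyl)-4,4,5,5-tetramethyl-1,3,2-dioxaborolane | BrCB1OC(C)(C)C(C)(C)O1 | starting material
2 | benzyl alcohol | OCc1ccccc1 | starting material
3 | 2-[(benzyloxy)methyl]-4,4,5,5-tetramethyl-1,3,2-dioxaborolane | c1ccccc1COCB1OC(C)(C)C(C)(C)O1 | intermediate
4 | (1R,2R)-1,2-dicyclohexylethane-1,2-diol | O[C@H](C1CCCCC1)[C@H](O)C1CCCCC1 | starting material
5 | [(benzyloxy)methyl]boronic acid | OB(O)COCc1ccccc1 | intermediate (not isolated)
6 | (4R,5R)-2-[(benzyloxy)methyl]-4,5-dicyclohexyl-1,3,2-dioxaborolane | c1ccccc1COCB1O[C@H](C2CCCCC2)[C@@H](C3CCCCC3)O1 | intermediate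
7 | (4R,5R)-2-[(1S)-2-(benzyloxy)-1-chloroethyl]-4,5-dicyclohexyl-1,3,2-dioxaborolane | c1ccccc1COC[C@@H](Cl)B1O[C@H](C2CCCCC2)[C@@H](C3CCCCC3)O1 | intermediate (not isolated)
8 | (4R,5R)-2-[(2S)-1-(benzyloxy)propan-2-yl]-4,5-dicyclohexyl-1,3,2-dioxaborolane | c1ccccc1COC[C@H](C)B1O[C@H](C2CCCCC2)[C@@H](C3CCCCC3)O1 | intermediate
9 | (4R,5R)-2-[(1S,2S)-3-(benzyloxy)-1-chloro-2-methylpropyl]-4,5-dicyclohexyl-1,3,2-dioxaborolane | c1ccccc1COC[C@H](C)[C@@H](Cl)B1O[C@H](C2CCCCC2)[C@@H](C3CCCCC3)O1 | intermediate (not isolated)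
10 | (4R,5R)-2-[(1R,2S)-1,3-bis(benzyloxy)-2-methylpropyl]-4,5-dicyclohexyl-1,3,2-dioxaborolane (key-step precursor) | c1ccccc1COC[C@H](C)[C@H](OCc1ccccc1)B1O[C@H](C2CCCCC2)[C@@H](C3CCCCC3)O1 | intermediate
11 | (4R,5R)-2-[(1S,2S,3S)-2,4-bis(benzyloxy)-1-chloro-3-methylbutyl]-4,5-dicyclohexyl-1,3,2-dioxaborolane | c1ccccc1COC[C@H](C)[C@H](OCc1ccccc1)[C@@H](Cl)B1O[C@H](C2CCCCC2)[C@@H](C3CCCCC3)O1 | intermediate (not isolated)
12 | (4R,5R)-2-[(2S,3R,4S)-3,5-bis(benzyloxy)-4-methylpentan-2-yl]-4,5-dicyclohexyl-1,3,2-dioxaborolane (key-step product) | c1ccccc1COC[C@H](C)[C@H](OCc1ccccc1)[C@H](C)B1O[C@H](C2CCCCC2)[C@@H](C3CCCCC3)O1 | intermediate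
13 | (4R,5R)-2-[(2R,3R,4S)-3,5-bis(benzyloxy)-2,4-dimethylpentyl]-4,5-dicyclohexyl-1,3,2-dioxaborolane | c1ccccc1COC[C@H](C)[C@H](OCc1ccccc1)[C@H](C)CB1O[C@H](C2CCCCC2)[C@@H](C3CCCCC3)O1 | intermediate
14 | (2S,3R,4R)-5-[(4R,5R)-4,5-dicyclohexyl-1,3,2-dioxaborolan-2-yl]-2,4-dimethylpentane-1,3-diol | OC[C@H](C)[C@H](O)[C@H](C)CB1O[C@H](C2CCCCC2)[C@@H](C3CCCCC3)O1 | intermediate
15 | (4R,5R)-2-{(2R,3R,4S)-3,5-bis[(tert-butyldimethylsilyl)oxy]-2,4-dimethylpentyl}-4,5-dicyclohexyl-1,3,2-dioxaborolane | CC(C)(C)[Si](C)(C)OC[C@H](C)[C@H](O[Si](C)(C)C(C)(C)C)[C@H](C)CB1O[C@H](C2CCCCC2)[C@@H](C3CCCCC3)O1 | intermediate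
16 | potassium {(2R,3R,4S)-3,5-bis[(tert-butyldimethylsilyl)oxy]-2,4-dimethylpentyl}trifluoroborate | CC(C)(C)[Si](C)(C)OC[C@H](C)[C@H](O[Si](C)(C)C(C)(C)C)[C@H](C)C[B-](F)(F)F.[K+] | intermediate
17 | ethyl acetoacetate | CCOC(=O)CC(C)=O | starting material
18 | ethyl (E)-3-[(trifluoromethylsulfonyl)oxy]but-2-enoate | CCOC(=O)/C=C(\C)OS(=O)(=O)C(F)(F)F | intermediate
19 | ethyl (2E,5R,6R,7S)-6,8-bis[(tert-butyldimethylsilyl)oxy]-3,5,7-trimethyloct-2-enoate | CC(C)(C)[Si](C)(C)OC[C@H](C)[C@H](O[Si](C)(C)C(C)(C)C)[C@H](C)C/C(C)=C/C(=O)OCC | intermediate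
20 | ethyl (2E,5R,6R,7S)-6-[(tert-butyldimethylsilyl)oxy]-8-hydroxy-3,5,7-trimethyloct-2-enoate | OC[C@H](C)[C@H](O[Si](C)(C)C(C)(C)C)[C@H](C)C/C(C)=C/C(=O)OCC | intermediate
21 | ethyl (2E,5R,6R,7R)-6-[(tert-butyldimethylsilyl)oxy]-3,5,7-trimethyl-8-oxooct-2-enoate | O=C[C@H](C)[C@H](O[Si](C)(C)C(C)(C)C)[C@H](C)C/C(C)=C/C(=O)OCC | intermediate
22 | (tert-butyldimethylsilyloxy)acetaldehyde | CC(C)(C)[Si](C)(C)OCC=O | starting material
23 | rac-1-[(tert-butyldimethylsilyl)oxy]pent-3-yn-2-ol | CC#CC(O)CO[Si](C)(C)C(C)(C)C | intermediate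
24 | 1-[(tert-butyldimethylsilyl)oxy]pent-3-yn-2-one | CC#CC(=O)CO[Si](C)(C)C(C)(C)C | intermediate
25 | (R)-1-[(tert-butyldimethylsilyl)oxy]pent-3-yn-2-ol | CC#C[C@@H](O)CO[Si](C)(C)C(C)(C)C | intermediate
26 | (R)-1-[(tert-butyldimethylsilyl)oxy]pent-3-yn-2-yl methanesulfonate | CC#C[C@@H](OS(C)(=O)=O)CO[Si](C)(C)C(C)(C)C | intermediate
27 | ethyl (2E,5R,6R,7S,8R,9S)-6-[(tert-butyldimethylsilyl)oxy]-9-{[(tert-butyldimethylsilyl)oxy]methyl}-8-hydroxy-3,5,7-trimethyldodec-2-en-10-ynoate | CC#C[C@@H](CO[Si](C)(C)C(C)(C)C)[C@@H](O)[C@H](C)[C@H](O[Si](C)(C)C(C)(C)C)[C@H](C)C/C(C)=C/C(=O)OCC | intermediate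
28 | (10E)-11-(tributylstannyl) alkene from 27 (C11 vinylstannane) | CCCC[Sn](CCCC)(CCCC)/C(C)=C/[C@@H](CO[Si](C)(C)C(C)(C)C)[C@@H](O)[C@H](C)[C@H](O[Si](C)(C)C(C)(C)C)[C@H](C)C/C(C)=C/C(=O)OCC | intermediate (not isolated)
29 | ethyl (2E,5R,6R,7S,8R,9S,10E)-6-[(tert-butyldimethylsilyl)oxy]-9-{[(tert-butyldimethylsilyl)oxy]methyl}-8-hydroxy-11-iodo-3,5,7-trimethyldodeca-2,10-dienoate | I/C(C)=C/[C@@H](CO[Si](C)(C)C(C)(C)C)[C@@H](O)[C@H](C)[C@H](O[Si](C)(C)C(C)(C)C)[C@H](C)C/C(C)=C/C(=O)OCC | intermediate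
30 | (2E,5R,6R,7S,8R,9S,10E)-6-[(tert-butyldimethylsilyl)oxy]-9-{[(tert-butyldimethylsilyl)oxy]methyl}-8-hydroxy-11-iodo-3,5,7-trimethyldodeca-2,10-dienoic acid | I/C(C)=C/[C@@H](CO[Si](C)(C)C(C)(C)C)[C@@H](O)[C@H](C)[C@H](O[Si](C)(C)C(C)(C)C)[C@H](C)C/C(C)=C/C(=O)O | intermediate
31 | prop-2-yn-1-ol | C#CCO | starting material
32 | (E)-3-(tributylstannyl)prop-2-en-1-ol | CCCC[Sn](CCCC)(CCCC)/C=C/CO | intermediate
33 | (E)-3-(tributylstannyl)prop-2-enal | CCCC[Sn](CCCC)(CCCC)/C=C/C=O | intermediate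
34 | (1E,3S,4S)-4-methyl-1-(tributylstannyl)hexa-1,5-dien-3-ol | CCCC[Sn](CCCC)(CCCC)/C=C/[C@@H](O)[C@@H](C)C=C | intermediate
35 | (1E,3S,4S)-4-methyl-1-(tributylstannyl)hexa-1,5-dien-3-yl prop-2-enoate | CCCC[Sn](CCCC)(CCCC)/C=C/[C@@H](OC(=O)C=C)[C@@H](C)C=C | intermediate
36 | (5S,6S)-5-methyl-6-[(E)-2-(tributylstannyl)ethenyl]-5,6-dihydro-2H-pyran-2-one (trans) | CCCC[Sn](CCCC)(CCCC)/C=C/[C@H]1OC(=O)C=C[C@@H]1C | intermediate
37 | (R)-3-bromo-2-methylpropan-1-ol | OC[C@@H](C)CBr | starting material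
38 | (R)-(3-bromo-2-methylpropoxy)(tert-butyl)dimethylsilane | CC(C)(C)[Si](C)(C)OC[C@@H](C)CBr | intermediate
39 | (S)-tert-butyldimethyl[(2-methylpent-4-yn-1-yl)oxy]silane | CC(C)(C)[Si](C)(C)OC[C@@H](C)CC#C | intermediate
40 | tert-butyldimethyl{[(2S,4E)-2-methyl-5-(4,4,5,5-tetramethyl-1,3,2-dioxaborolan-2-yl)pent-4-en-1-yl]oxy}silane | CC(C)(C)[Si](C)(C)OC[C@@H](C)C/C=C/B1OC(C)(C)C(C)(C)O1 | intermediate
41 | (2S,4E)-2-methyl-5-(4,4,5,5-tetramethyl-1,3,2-dioxaborolan-2-yl)pent-4-en-1-ol | OC[C@@H](C)C/C=C/B1OC(C)(C)C(C)(C)O1 | intermediate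
42 | (2S,4E)-2-methyl-5-(4,4,5,5-tetramethyl-1,3,2-dioxaborolan-2-yl)pent-4-enal | O=C[C@@H](C)C/C=C/B1OC(C)(C)C(C)(C)O1 | intermediate
43 | 2-[(1E,4S,5Z)-6-iodo-4-methylhepta-1,5-dien-1-yl]-4,4,5,5-tetramethyl-1,3,2-dioxaborolane | C/C(I)=C/[C@@H](C)C/C=C/B1OC(C)(C)C(C)(C)O1 | intermediate
44 | (5S,6R)-5-methyl-6-[(1E,3Z,5S,7E)-3,5-dimethyl-8-(4,4,5,5-tetramethyl-1,3,2-dioxaborolan-2-yl)octa-1,3,7-trien-1-yl]-5,6-dihydro-2H-pyran-2-one | CC(=C/[C@@H](C)C/C=C/B1OC(C)(C)C(C)(C)O1)/C=C/[C@H]1OC(=O)C=C[C@@H]1C | intermediate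
45 | (2E,5R,6R,7S,8R,9S,10E,12E,15S,16Z,18E)-6-[(tert-butyldimethylsilyl)oxy]-9-{[(tert-butyldimethylsilyl)oxy]methyl}-8-hydroxy-3,5,7,11,15,17-hexamethyl-19-[(2R,3S)-3-methyl-6-oxo-3,6-dihydro-2H-pyran-2-yl]nonadeca-2,10,12,16,18-pentaenoic acid | CC(=C/[C@@H](C)C/C=C/C(C)=C/[C@@H](CO[Si](C)(C)C(C)(C)C)[C@@H](O)[C@H](C)[C@H](O[Si](C)(C)C(C)(C)C)[C@H](C)C/C(C)=C/C(=O)O)/C=C/[C@H]1OC(=O)C=C[C@@H]1C | intermediate
46 | (2E,5R,6R,7R,9S,10E,12E,15S,16Z,18E)-6-[(tert-butyldimethylsilyl)oxy]-9-{[(tert-butyldimethylsilyl)oxy]methyl}-3,5,7,11,15,17-hexamethyl-19-[(2R,3S)-3-methyl-6-oxo-3,6-dihydro-2H-pyran-2-yl]-8-oxononadeca-2,10,12,16,18-pentaenoic acid | CC(=C/[C@@H](C)C/C=C/C(C)=C/[C@@H](CO[Si](C)(C)C(C)(C)C)C(=O)[C@H](C)[C@H](O[Si](C)(C)C(C)(C)C)[C@H](C)C/C(C)=C/C(=O)O)/C=C/[C@H]1OC(=O)C=C[C@@H]1C | intermediate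
47 | (2E,5R,6R,7R,9S,10E,12E,15S,16Z,18E)-6-hydroxy-9-(hydroxymethyl)-3,5,7,11,15,17-hexamethyl-19-[(2R,3S)-3-methyl-6-oxo-3,6-dihydro-2H-pyran-2-yl]-8-oxononadeca-2,10,12,16,18-pentaenoic acid | CC(=C/[C@@H](C)C/C=C/C(C)=C/[C@@H](CO)C(=O)[C@H](C)[C@H](O)[C@H](C)C/C(C)=C/C(=O)O)/C=C/[C@H]1OC(=O)C=C[C@@H]1C | target

**Totals and risks**

Total step count: 35. Longest linear sequence: 18 steps (steps 1–9, 11–13, 18–20, 33–35).

Steps most likely to fail:

Step 33. The aqueous base of the Suzuki coupling may open or hydrolyse the dihydropyranone (hydroxide attack or γ-deprotonation with elimination of the carboxylate), and the carboxylate salt of 30 may slow the reaction so that this exposure is prolonged. The fallback brings the lactone in last under neutral conditions and sets out from 42, 30 and 36. Aldehyde 42 is olefinated with the α-bromo ylide made from ethyltriphenylphosphonium bromide (n-BuLi, then 1,2-dibromotetrafluoroethane, then NaN(SiMe3)2, −78 °C) to give 2-[(1E,4S,5Z)-6-bromo-4-methylhepta-1,5-dien-1-yl]-4,4,5,5-tetramethyl-1,3,2-dioxaborolane F1. Its boronate is coupled with iodide 30 under the conditions of step 33; the hindered vinyl bromide should not undergo oxidative addition at room temperature, and this gives the C1–C17 bromo acid (2E,5R,6R,7S,8R,9S,10E,12E,15S,16Z)-17-bromo-6-[(tert-butyldimethylsilyl)oxy]-9-{[(tert-butyldimethylsilyl)oxy]methyl}-8-hydroxy-3,5,7,11,15-pentamethyloctadeca-2,10,12,16-tetraenoic acid F2. A Stille coupling of F2 with stannane 36 (Pd2(dba)3, P(t-Bu)3, NMP, 50 °C) then returns to 45.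

Step 19. The hydropalladation may not discriminate well enough between C10 and C11, or the homopropargylic oxygens may steer tin to C10, which would give regioisomeric stannanes and iodides. The fallback uses a thermodynamically controlled hydrozirconation and sets out from 27. The C8 hydroxyl is capped (TMSCl, imidazole) to give the 8-O-trimethylsilyl ether of 27 F3. Excess Cp2Zr(H)Cl in THF at rt to 40 °C lets zirconium migrate by reversible β-hydride elimination to the less hindered C11 (the trisubstituted enoate is expected to react slowly under these conditions), and iodinolysis gives the 8-O-trimethylsilyl ether of 29 F4. Citric acid in MeOH removes the TMS group and returns to 29.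

Step 11 (with step 9). Fluoride exchange on the hindered diol ester may stop short, and transmetalation of the β-branched alkyltrifluoroborate may be slower than hydrolysis of the activated enol triflate. The fallback replaces boron by zinc and sets out from 15. Oxidation (H2O2, NaOH, THF) gives (2R,3R,4S)-3,5-bis[(tert-butyldimethylsilyl)oxy]-2,4-dimethylpentan-1-ol F5 and returns the director 4. I2, PPh3 and imidazole give the corresponding primary iodide (CH2I in place of CH2OH) F6. Zinc insertion (activated Zn, LiCl, THF, 40 °C) gives the alkylzinc iodide F7, which is used without isolation. Negishi coupling of F7 with triflate 18 (Pd(PPh3)4, THF, rt) returns to 19.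

**Further compounds**
F1 | step 33 | 2-[(1E,4S,5Z)-6-bromo-4-methylhepta-1,5-dien-1-yl]-4,4,5,5-tetramethyl-1,3,2-dioxaborolane | C/C(Br)=C/[C@@H](C)C/C=C/B1OC(C)(C)C(C)(C)O1
F2 | step 33 | (2E,5R,6R,7S,8R,9S,10E,12E,15S,16Z)-17-bromo-6-[(tert-butyldimethylsilyl)oxy]-9-{[(tert-butyldimethylsilyl)oxy]methyl}-8-hydroxy-3,5,7,11,15-pentamethyloctadeca-2,10,12,16-tetraenoic acid | C/C(Br)=C/[C@@H](C)C/C=C/C(C)=C/[C@@H](CO[Si](C)(C)C(C)(C)C)[C@@H](O)[C@H](C)[C@H](O[Si](C)(C)C(C)(C)C)[C@H](C)C/C(C)=C/C(=O)O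
F3 | step 19 | 8-O-trimethylsilyl ether of 27 | CC#C[C@@H](CO[Si](C)(C)C(C)(C)C)[C@@H](O[Si](C)(C)C)[C@H](C)[C@H](O[Si](C)(C)C(C)(C)C)[C@H](C)C/C(C)=C/C(=O)OCC
F4 | step 19 | 8-O-trimethylsilyl ether of 29 | I/C(C)=C/[C@@H](CO[Si](C)(C)C(C)(C)C)[C@@H](O[Si](C)(C)C)[C@H](C)[C@H](O[Si](C)(C)C(C)(C)C)[C@H](C)C/C(C)=C/C(=O)OCC
F5 | step 11 | (2R,3R,4S)-3,5-bis[(tert-butyldimethylsilyl)oxy]-2,4-dimethylpentan-1-ol | CC(C)(C)[Si](C)(C)OC[C@H](C)[C@H](O[Si](C)(C)C(C)(C)C)[C@H](C)CO
F6 | step 11 | primary iodide from F5 (CH2I in place of CH2OH) | CC(C)(C)[Si](C)(C)OC[C@H](C)[C@H](O[Si](C)(C)C(C)(C)C)[C@H](C)CI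
F7 | step 11 | alkylzinc iodide from F6 (not isolated) | CC(C)(C)[Si](C)(C)OC[C@H](C)[C@H](O[Si](C)(C)C(C)(C)C)[C@H](C)C[Zn]I
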